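**Strategy.** The benzo ring is disconnected at C3a–C4 and C7–C7a, leaving the pyrrole ring as the starting core. The plan exploits two features of the target: the ring-fusion bond C3a–C7a is a pyrrole C=C bond, and the brominated C6 of the benzo ring lies para to C3a. A Diels–Alder reaction between 3-nitro-1-tosylpyrrole (nitro on the future C3a, sulfonyl on nitrogen as second activator) and 2-bromobuta-1,3-diene closes the six-membered ring, delivers the C6 bromine and, through loss of nitrous acid, restores the pyrrole in one operation. Dehydrogenation, removal of the sulfonyl group and bromination at C3 and C2 complete the route.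

Key step: step 3

Remark: 3,4-dibromobut-1-ene is taken to be purchasable and is used cold and freshly distilled, because it equilibrates with 1,4-dibromobut-2-ene on warming. No isolated compound of the route has a stereocentre; the two that arise in the cycloadduct are lost in the same step.

Step 1
Reactants: 1 3-nitro-1H-pyrrole; 2 4-methylbenzenesulfonyl chloride
Product: 4 3-nitro-1-(4-methylphenylsulfonyl)-1H-pyrrole, via sodium 3-nitropyrrol-1-ide 3 (not isolated)
Conditions: NaH (1.1 equiv), THF, 0 °C; then 2 (1.1 equiv), 0 °C → rt
Reagents that add atoms: 4-methylbenzenesulfonyl chloride (2), Cc1ccc(cc1)S(=O)(=O)Cl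
Why: The nitro group makes the pyrrole N–H acidic enough for clean deprotonation by NaH, and the nitrogen anion attacks the sulfonyl chloride at sulfur (N-sulfonylation of an azole anion), which installs the second electron-withdrawing group the dienophile needs.

Step 2
Reactants: 5 3,4-dibromobut-1-ene
Product: 6 2-bromobuta-1,3-diene
Conditions: 5 added dropwise to powdered KOH (2.5 equiv), Bu4NBr (cat.), paraffin oil, 80 °C, 150 mbar; diene distilled as formed into a −78 °C trap over BHT
Reagents that add atoms: none
Why: Base-induced E2 dehydrobromination in which hydroxide removes the allylic, bromine-bearing C3 hydrogen and the primary C4 bromide leaves, the same 1,2-elimination that turns the 3,4-dichloride into 2-chlorobuta-1,3-diene; distilling the diene out as it forms should keep it from polymerising.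

Step 3
Reactants: 4 3-nitro-1-(4-methylphenylsulfonyl)-1H-pyrrole; 6 2-bromobuta-1,3-diene
Product: 8 6-bromo-1-(4-methylphenylsulfonyl)-4,7-dihydro-1H-indole, via cis-fused 3a-nitro cycloadduct 7 (not isolated)
Conditions: 6 (8 equiv), BHT (5 mol%), toluene, sealed tube, 140 °C, 48 h
Reagents that add atoms: none
Why: This is a polar, asynchronous normal-electron-demand Diels–Alder reaction in which the N-sulfonyl and C3-nitro groups make the pyrrole C2=C3 bond an electron-poor nitroalkene, followed by thermal elimination of nitrous acid (the C7a hydrogen and the C3a nitro group of 7), which re-aromatises the pyrrole and makes the addition irreversible. The closest known reaction type is the sealed-tube cycloaddition of N-sulfonyl nitropyrroles and nitroindoles with simple dienes, which ends in loss of nitrous acid and benzannulated products; the bromodiene is a less nucleophilic member of the same diene class. The six-membered ring is closed by intermolecular [4+2] cycloaddition, with C3a–C4 and C7–C7a formed suprafacially in one event. The two stereocentres of 7 (C3a and C7a) arise cis through suprafacial addition to the dienophile, as a racemate, and both vanish on elimination, so 8 has none. The step needs regioselectivity: pyrrole C2, β to the nitro group, is the electrophilic terminus and should bond to diene C1, the terminus made more nucleophilic by lone-pair donation from bromine on C2, which places bromine para to the nitro-bearing carbon, that is at C6; the bias is modest, so some 5-bromo isomer is expected and would be removed by chromatography or by crystallisation after step 4. A large excess of diene and a radical inhibitor offset its polymerisation at the temperature required.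

Step 4
Reactants: 8 6-bromo-1-(4-methylphenylsulfonyl)-4,7-dihydro-1H-indole
Product: 9 6-bromo-1-(4-methylphenylsulfonyl)-1H-indole
Conditions: DDQ (1.2 equiv), toluene, rt → 60 °C
Reagents that add atoms: none
Why: DDQ dehydrogenation of a 1,4-cyclohexadiene by hydride abstraction from a doubly allylic CH2 and proton loss is driven by formation of the benzene ring; the vinyl bromide becomes the aryl bromide, the sulfonamide is inert, and any material already aromatised in step 3 converges on the same product.

Step 5
Reactants: 9 6-bromo-1-(4-methylphenylsulfonyl)-1H-indole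
Product: 10 6-bromo-1H-indole
Conditions: KOH (5 equiv), EtOH–THF–H2O, 70 °C
Reagents that add atoms: none
Why: Nucleophilic desulfonylation in which hydroxide attacks sulfur and expels the indole nitrogen as a stabilised leaving group that the solvent protonates, a standard cleavage of N-sulfonylindoles that leaves the aryl bromide untouched; aqueous ethanol avoids build-up of an alkylating sulfonate ester.

Step 6
Reactants: 10 6-bromo-1H-indole; 11 N-bromosuccinimide
Product: 13 2,3,6-tribromo-1H-indole, via 3,6-dibromo-1H-indole 12 (not isolated)
Conditions: 11 (2.05 equiv), silica gel, CH2Cl2, 0 °C → rt, dark; aqueous Na2S2O3/NaHCO3 work-up, product stored cold and dark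
Reagents that add atoms: N-bromosuccinimide (11), O=C1CCC(=O)N1Br
Why: Electrophilic aromatic substitution on the electron-rich pyrrole ring, in which the first bromine enters the most nucleophilic position C3 and the second equivalent brominates C2 of the 3-bromoindole (attack at C3 and 1,2-shift of bromine, or direct C2 attack), while the benzo ring, deactivated by the C6 bromine, is left alone; anhydrous silica-supported conditions are an established way to 2,3-dibromoindoles and should suppress oxindole formation.

**Compound list**

1 | 3-nitro-1H-pyrrole | [O-][N+](=O)c1cc[nH]c1 | starting material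
2 | 4-methylbenzenesulfonyl chloride | Cc1ccc(cc1)S(=O)(=O)Cl | starting material
3 | sodium 3-nitropyrrol-1-ide | [Na+].[O-][N+](=O)c1cc[n-]c1 | intermediate (not isolated)
4 | 3-nitro-1-(4-methylphenylsulfonyl)-1H-pyrrole | Cc1ccc(cc1)S(=O)(=O)n1ccc(c1)[N+](=O)[O-] | intermediate
5 | 3,4-dibromobut-1-ene (racemic) | C=CC(Br)CBr | starting material
6 | 2-bromobuta-1,3-diene | C=CC(Br)=C | intermediate
7 | cis-6-bromo-3a-nitro-1-(4-methylphenylsulfonyl)-3a,4,7,7a-tetrahydro-1H-indole (racemic; 3a-nitro and 7a-H on the same face; one enantiomer drawn) | Cc1ccc(cc1)S(=O)(=O)N1C=C[C@]2(CC=C(Br)C[C@@H]12)[N+](=O)[O-] | intermediate (not isolated)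
8 | 6-bromo-1-(4-methylphenylsulfonyl)-4,7-dihydro-1H-indole | Cc1ccc(cc1)S(=O)(=O)n1ccc2CC=C(Br)Cc21 | intermediate
9 | 6-bromo-1-(4-methylphenylsulfonyl)-1H-indole | Cc1ccc(cc1)S(=O)(=O)n1ccc2ccc(Br)cc21 | intermediate
10 | 6-bromo-1H-indole | Brc1ccc2cc[nH]c2c1 | intermediate
11 | N-bromosuccinimide | O=C1CCC(=O)N1Br | starting material
12 | 3,6-dibromo-1H-indole | Brc1ccc2c(Br)c[nH]c2c1 | intermediate (not isolated)
13 | 2,3,6-tribromo-1H-indole | Brc1ccc2c(Br)c(Br)[nH]c2c1 | target

Total step count: 6
Longest linear sequence: 5 steps (steps 1, 3, 4, 5, 6); step 2 is a one-step side branch.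

**Steps most likely to fail**

1. Step 3. The weakly activated bromodiene may polymerise faster than it adds, and the modest directing effect of bromine may give poor regiocontrol, so that the 5-bromo series contaminates the 6-bromo series. The fallback sets out from 4 and comes back to the route at 9. Compound 4 would be heated with trans-1-methoxy-3-(trimethylsilyloxy)buta-1,3-diene (toluene, sealed tube, 90–110 °C), a far more nucleophilic diene whose two oxygen substituents both steer its unsubstituted terminus to pyrrole C2. The cis-fused cycloadduct 4-methoxy-3a-nitro-1-(4-methylphenylsulfonyl)-6-(trimethylsilyloxy)-3a,4,7,7a-tetrahydro-1H-indole F1 would not be isolated; loss of nitrous acid and methanol, then desilylation on acidic work-up, should give 1-(4-methylphenylsulfonyl)-1H-indol-6-ol F2. Triflation (Tf2O, pyridine, CH2Cl2, 0 °C) would give 1-(4-methylphenylsulfonyl)-1H-indol-6-yl trifluoromethanesulfonate F3. Miyaura borylation (B2pin2, Pd(dppf)Cl2, KOAc, dioxane, 90 °C) would give 6-(4,4,5,5-tetramethyl-1,3,2-dioxaborolan-2-yl)-1-(4-methylphenylsulfonyl)-1H-indole F4, and bromodeboronation with CuBr2 (MeOH–H2O, 80 °C) would give 9.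

2. Step 6. The unprotected indole may be over-oxidised (oxindole formation, attack on the benzo ring), and the acid- and light-sensitive product may decompose during isolation. The fallback sets out from 9 and comes back at 13, keeping the sulfonyl group on nitrogen until the end. Bromination of 9 at C3 (Br2, CH2Cl2, 0 °C → rt) would give 3,6-dibromo-1-(4-methylphenylsulfonyl)-1H-indole F5. Directed deprotonation at C2 (LiN(iPr)2, THF, −78 °C) would give 3,6-dibromo-2-lithio-1-(4-methylphenylsulfonyl)-1H-indole F6, not isolated, which would be quenched with 1,2-dibromo-1,1,2,2-tetrachloroethane to give 2,3,6-tribromo-1-(4-methylphenylsulfonyl)-1H-indole F7. Mild cleavage of the sulfonamide (KOH, aqueous EtOH–THF, rt) would then give 13.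

3. Step 2. Allylic transposition of 5 to the 1,4-dibromide ahead of elimination would lead to the 1-bromo diene, and the product may polymerise in the hot alkaline still. The fallback sets out from tosyl chloride 2 and purchased 3-bromobut-3-en-1-ol F8 and comes back at 6. Sulfonylation (2, Et3N, DMAP cat., CH2Cl2, 0 °C) would give 3-bromobut-3-en-1-yl 4-methylbenzenesulfonate F9. E2 elimination (potassium tert-butoxide, DMSO, rt, reduced pressure, diene condensed at −78 °C over BHT) would then give 6. The vinyl bromide is in place from the start, so the position of bromine is not at stake.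

**Further compounds**

F1 | step 3 | cis-fused 4-methoxy-3a-nitro-1-(4-methylphenylsulfonyl)-6-(trimethylsilyloxy)-3a,4,7,7a-tetrahydro-1H-indole (racemic, mixture of C4 epimers, not isolated) | Cc1ccc(cc1)S(=O)(=O)N1C=C[C@]2(C(OC)C=C(O[Si](C)(C)C)C[C@@H]12)[N+](=O)[O-]
F2 | step 3 | 1-(4-methylphenylsulfonyl)-1H-indol-6-ol | Cc1ccc(cc1)S(=O)(=O)n1ccc2ccc(O)cc21
F3 | step 3 | 1-(4-methylphenylsulfonyl)-1H-indol-6-yl trifluoromethanesulfonate | Cc1ccc(cc1)S(=O)(=O)n1ccc2ccc(OS(=O)(=O)C(F)(F)F)cc21
F4 | step 3 | 6-(4,4,5,5-tetramethyl-1,3,2-dioxaborolan-2-yl)-1-(4-methylphenylsulfonyl)-1H-indole | Cc1ccc(cc1)S(=O)(=O)n1ccc2ccc(cc21)B1OC(C)(C)C(C)(C)O1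
F5 | step 6 | 3,6-dibromo-1-(4-methylphenylsulfonyl)-1H-indole | Cc1ccc(cc1)S(=O)(=O)n1cc(Br)c2ccc(Br)cc21
F6 | step 6 | 3,6-dibromo-2-lithio-1-(4-methylphenylsulfonyl)-1H-indole (not isolated) | Cc1ccc(cc1)S(=O)(=O)n1c([Li])c(Br)c2ccc(Br)cc21
F7 | step 6 | 2,3,6-tribromo-1-(4-methylphenylsulfonyl)-1H-indole | Cc1ccc(cc1)S(=O)(=O)n1c(Br)c(Br)c2ccc(Br)cc21
F8 | step 2 | 3-bromobut-3-en-1-ol (purchased) | OCCC(Br)=C
F9 | step 2 | 3-bromobut-3-en-1-yl 4-methylbenzenesulfonate | Cc1ccc(cc1)S(=O)(=O)OCCC(Br)=C
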